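The synthesis rests on cutting the C8–C9 single bond. This bond joins the C7=C8 vinyl group on the fully substituted epoxide carbon C6 of ring A to the methyl-bearing C9 of the polyene. Because C8 is an unbranched CH beside a quaternary carbon, it is carried as the terminal alkyne C7≡C8–H. In the last step one flask hydroborates this epoxy alkynyl palmitate to the (E)-alkenylboronate. The same flask then couples it (Suzuki–Miyaura) with the C9 iodide of the octaenyl ε-ring palmitate, which fixes the C7=C8 geometry and completes the diester. The iodide comes from a symmetric C18 diiodide (C9–C9'). Both rings come from (R)-phorenol.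

Key step: step 18

Remark: carotenoid numbering is used (ring A = C1–C6 with the 5,6-epoxide, ε ring = C1'–C6'). The (R,R)-catalyst of step 1 is assumed to give the (R)-alcohol by analogy with aryl and alkynyl ketones; otherwise the (S,S)-catalyst is taken. All polyene steps run under argon in dim light.

Step 1
Reactants: 1 ketoisophorone (2,6,6-trimethylcyclohex-2-ene-1,4-dione)
Product: 2 (4R)-4-hydroxy-2,6,6-trimethylcyclohex-2-en-1-one ((R)-phorenol)
Conditions: RuCl[(R,R)-TsDPEN](p-cymene) (0.5 mol %), KOH (1 mol %), i-PrOH, 25 °C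
Reagents that add atoms: none
Why: Noyori-type asymmetric transfer hydrogenation should reduce only the unhindered C4 carbonyl (C1 is flanked by the quaternary carbon and the methyl-bearing alkene carbon), and the catalyst, which places the alkene side as the π-substituent in its six-membered transition state, sets the single (R)-carbinol centre from which all other stereocentres are relayed.

Step 2
Reactants: 2 (R)-phorenol
Product: 3 (4R)-4-(tert-butyldimethylsilyloxy)-2,6,6-trimethylcyclohex-2-en-1-one
Conditions: TBSCl, imidazole, DMF, 25 °C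
Reagents that add atoms: tert-butyldimethylsilyl chloride, CC(C)(C)[Si](C)(C)Cl
Why: Imidazole-promoted silylation of a secondary alcohol, which leaves the stereocentre untouched.

Step 3
Reactants: 3 silyl ether of (R)-phorenol
Product: 5 (4S)-4-(tert-butyldimethylsilyloxy)-2,6,6-trimethylcyclohex-1-en-1-yl trifluoromethanesulfonate, via lithium enolate 4 (not isolated)
Conditions: LiBH(s-Bu)3, THF, −78 °C; then PhNTf2, −78 → 25 °C
Reagents that add atoms: N-phenylbis(trifluoromethanesulfonimide), O=S(=O)(N(c1ccccc1)S(=O)(=O)C(F)(F)F)C(F)(F)F; LiBH(s-Bu)3, [Li+].CCC(C)[BH-](C(C)CC)C(C)CC (lithium only in 4)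
Why: Conjugate hydride reduction of an α-methyl, β-unsubstituted cyclohexenone whose carbonyl is too hindered for 1,2-attack gives one regiodefined enolate that is O-sulfonylated in the same flask (reductive enolate trapping), no stereocentre being formed and the descriptor of the carbinol carbon changing only by the priority rules.

Step 4
Reactants: 5 enol triflate
Product: 6 tert-butyldimethyl{[(1S)-3,5,5-trimethyl-4-(trimethylsilylethynyl)cyclohex-3-en-1-yl]oxy}silane
Conditions: Me3SiC≡CH, Pd(PPh3)4 (5 mol %), CuI (10 mol %), Et3N, DMF, 25–50 °C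
Reagents that add atoms: trimethylsilylacetylene, C#C[Si](C)(C)C
Why: Sonogashira coupling brings in C7 and C8, the slim copper acetylide being a partner that hindered tetrasubstituted cyclohexenyl triflates accept.

Step 5
Reactants: 6 bis-silylated enyne
Product: 7 (1S)-4-ethynyl-3,5,5-trimethylcyclohex-3-en-1-ol
Conditions: Bu4NF (2.5 equiv), THF, 0 → 25 °C
Reagents that add atoms: none
Why: Fluoride-induced desilylation cleaves the O–Si and the C(sp)–Si bond in one operation and touches neither the enyne nor the stereocentre.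

Step 6
Reactants: 7 hydroxy enyne
Product: 8 (1R,3R,6R)-6-ethynyl-1,5,5-trimethyl-7-oxabicyclo[4.1.0]heptan-3-ol (epoxide syn to the hydroxyl group)
Conditions: VO(acac)2 (5 mol %), t-BuOOH (decane), toluene, 0 → 25 °C
Reagents that add atoms: tert-butyl hydroperoxide, CC(C)(C)OO
Why: Hydroxyl-directed vanadium-catalysed epoxidation of a homoallylic cyclohexenol, in which the C3 alkoxide binds the vanadium alkylperoxide and delivers oxygen to C5=C6 from its own face, sets C5 and C6 in one event, and the unbound face and the alkyne stay inert because there is no undirected background reaction.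

Step 7
Reactants: 8 syn-epoxy alcohol; 9 palmitic acid (hexadecanoic acid)
Product: 10 (1R,3S,6R)-6-ethynyl-1,5,5-trimethyl-7-oxabicyclo[4.1.0]heptan-3-yl hexadecanoate (ester anti to the epoxide)
Conditions: PPh3, DIAD, toluene/THF, 0 → 25 °C
Reagents that add atoms: none
Why: Mitsunobu esterification replaces the activated C3 oxygen by palmitate with SN2 inversion, so one step installs the ester and turns the syn into the required anti relationship (3S,5R,6S series), the epoxide oxygen lying on the face of the leaving group and being unable to take part.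

Step 8
Reactants: 3 silyl ether of (R)-phorenol
Product: 11 tert-butyldimethyl{[(1R)-3,5,5-trimethyl-4-methylidenecyclohex-2-en-1-yl]oxy}silane
Conditions: Cp2TiMe2 (3 equiv), toluene, 75 °C, dark
Reagents that add atoms: dimethyltitanocene, C[Ti](C)(C1C=CC=C1)C1C=CC=C1
Why: Petasis methylenation uses the non-basic carbene Cp2Ti=CH2, which olefinates hindered ketones by cycloaddition and cycloreversion and cannot deprotonate the γ-carbon that carries the stereocentre.

Step 9
Reactants: 11 exocyclic diene
Product: 13 [(1R,4R)-4-(tert-butyldimethylsilyloxy)-2,6,6-trimethylcyclohex-2-en-1-yl]methanol, via B-alkyl-9-BBN adduct 12 (not isolated)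
Conditions: 9-BBN, THF, 0 → 25 °C; then NaOH, H2O2, 0 °C
Reagents that add atoms: hydrogen peroxide, OO; 9-BBN, [H]B1C2CCCC1CCC2 (boron and its ring only in 12)
Why: Hydroboration–oxidation puts boron on the exocyclic CH2 only and hydrogen on C6' from the face anti to the pseudo-axial C1' methyl group of the envelope conformer that keeps the C3' silyloxy group pseudo-equatorial, that is on the face of C3'–O, so the CH2OH group should end trans to the silyloxy group (6'R).

Step 10
Reactants: 13 primary alcohol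
Product: 14 (1R,4R)-4-(tert-butyldimethylsilyloxy)-2,6,6-trimethylcyclohex-2-ene-1-carbaldehyde
Conditions: Dess–Martin periodinane, NaHCO3, CH2Cl2, 0 °C
Reagents that add atoms: none
Why: Buffered Dess–Martin oxidation is near neutral, so the β,γ-unsaturated aldehyde should neither epimerise at C6' nor move its double bond into conjugation.

Step 11
Reactants: 14 aldehyde
Product: 15 2-{(E)-2-[(1R,4R)-4-(tert-butyldimethylsilyloxy)-2,6,6-trimethylcyclohex-2-en-1-yl]ethenyl}-4,4,5,5-tetramethyl-1,3,2-dioxaborolane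
Conditions: Cl2CHBpin, CrCl2, LiI, THF, 25 °C
Reagents that add atoms: 2-(dichloromethyl)-4,4,5,5-tetramethyl-1,3,2-dioxaborolane, ClC(Cl)B1OC(C)(C)C(C)(C)O1
Why: Takai–Utimoto boryl-olefination adds a geminal dichromium reagent to the aldehyde and eliminates to the (E)-alkenylboronate, strongly so for α-branched aldehydes, under non-basic conditions that leave C6' intact.

Step 12
Reactants: 15 silyl-protected alkenylboronate
Product: 16 (1R,4R)-3,5,5-trimethyl-4-[(E)-2-(4,4,5,5-tetramethyl-1,3,2-dioxaborolan-2-yl)ethenyl]cyclohex-2-en-1-ol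
Conditions: HF·pyridine, pyridine, THF, 0 → 25 °C
Reagents that add atoms: none
Why: Pyridine-buffered HF desilylation is too weakly acidic to ionise the allylic C3'–O bond and should leave the pinacol boronate in place.

Step 13
Reactants: 16 allylic alcohol; 9 palmitic acid
Product: 17 (1R,4R)-3,5,5-trimethyl-4-[(E)-2-(4,4,5,5-tetramethyl-1,3,2-dioxaborolan-2-yl)ethenyl]cyclohex-2-en-1-yl hexadecanoate
Conditions: DCC, DMAP (cat.), CH2Cl2, 0 → 25 °C
Reagents that add atoms: none
Why: Steglich esterification acylates at oxygen, so C3' keeps its (R) configuration and the boronate is not affected.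

Step 14
Reactants: 18 but-2-yn-1-ol
Product: 21 (E)-3-iodobut-2-en-1-ol, via diisobutylaluminium but-2-ynoxide 19 (not isolated), via alkenylzirconocene chloride 20 (not isolated)
Conditions: i-Bu2AlH (1 equiv), THF, 0 °C; Cp2ZrCl2/i-Bu2AlH (1.3 equiv each), 0 → 25 °C; then I2, −78 → 0 °C
Reagents that add atoms: iodine, II; i-Bu2AlH, CC(C)C[AlH]CC(C)C (aluminium only in 19 and 20); Cp2ZrCl2, Cl[Zr](Cl)(C1C=CC=C1)C1C=CC=C1 (zirconium only in 20)
Why: Hydrozirconation–iodinolysis adds Cp2ZrHCl made in the flask syn to the alkyne with zirconium on the less hindered methyl-bearing carbon, remote from the bulky aluminium alkoxide, and iodine replaces zirconium with retention, which places iodine trans to CH2OH.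

Step 15
Reactants: 21 (E)-3-iodobut-2-en-1-ol
Product: 22 diethyl [(E)-3-iodobut-2-en-1-yl]phosphonate
Conditions: P(OEt)3, ZnI2, THF, reflux
Reagents that add atoms: triethyl phosphite, CCOP(OCC)OCC
Why: ZnI2-mediated one-flask phosphonylation of an allylic alcohol (Michaelis–Arbuzov type) passes through the allyl diethyl phosphite and forms the C–P bond at the unhindered CH2 terminus without touching the alkenyl iodide or its geometry.

Step 16
Reactants: 22 iodobutenylphosphonate (2.3 equiv); 23 (2E,4E,6E)-2,7-dimethylocta-2,4,6-trienedial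
Product: 26 (2E,4E,6E,8E,10E,12E,14E)-2,15-diiodo-6,11-dimethylhexadeca-2,4,6,8,10,12,14-heptaene, via sodium phosphonate anion 24 (not isolated), via iodopentaenal 25 (not isolated)
Conditions: NaN(SiMe3)2, THF, −78 °C; then 23, −78 → 0 °C, dark
Reagents that add atoms: NaN(SiMe3)2, [Na+].C[Si](C)(C)[N-][Si](C)(C)C (sodium only in 24)
Why: Two-directional Horner–Wadsworth–Emmons olefination of the symmetric dialdehyde with an allylic phosphonate anion is E-selective at C11=C12 and C11'=C12', and the amide base neither exchanges nor eliminates the alkenyl iodide, whose vinylic hydrogen is cis to iodine.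

Step 17
Reactants: 17 ε-ring alkenylboronate palmitate; 26 C18 diiodide (3 equiv)
Product: 27 (1R,4R)-4-[(1E,3E,5E,7E,9E,11E,13E,15E)-16-iodo-3,7,12-trimethylheptadeca-1,3,5,7,9,11,13,15-octaen-1-yl]-3,5,5-trimethylcyclohex-2-en-1-yl hexadecanoate
Conditions: Pd(OAc)2 (5 mol %), SPhos (10 mol %), K3PO4 (aq), THF, 25 °C, dark
Reagents that add atoms: none
Why: Suzuki–Miyaura alkenyl–alkenyl coupling forms C8'–C9' with retention at both sp2 carbons, the excess of the symmetric diiodide with its two equivalent C–I termini biases the outcome toward single coupling, and the non-polar surplus 26 is recovered by chromatography.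

Step 18
Reactants: 10 ring A epoxy alkynyl palmitate (1.3 equiv); 27 octaenyl iodide
Product: 29 (3S,5R,6S,3'R,6'R)-5,6-epoxy-5,6-dihydro-β,ε-carotene-3,3'-diyl dihexadecanoate, via ring A alkenylboronate 28 (not isolated)
Conditions: HBpin, Cy2BH (10 mol %), THF, 25 °C; then H2O, K3PO4, 27, Pd(OAc)2 (5 mol %), SPhos (10 mol %), THF, 25 °C, dark
Reagents that add atoms: pinacolborane, [H]B1OC(C)(C)C(C)(C)O1 (boron and pinacol only in 28)
Why: Cy2BH-catalysed hydroboration with pinacolborane adds H–B syn across C7≡C8 with boron on the terminal C8, because the fully substituted C6 blocks the other regiochemistry, so 28 should form as the E isomer only. After water and K3PO4 are added the cycle is that of a Suzuki–Miyaura alkenyl–alkenyl coupling: oxidative addition of zerovalent palladium into the C9–I bond of 27, base-assisted transfer of the C8 alkenyl group from boron and reductive elimination, each with retention, so C7=C8 and C9=C10 both end E. The closest known reaction type is the one-pot alkyne hydroboration/Suzuki–Miyaura diene synthesis used in iterative polyene assembly. No ring is closed and no stereocentre is formed, the five stereocentres being spectators. The step needs chemoselectivity for the C(sp2)–I bond over ionisation of the C6 vinyl epoxide and of the C3' allylic palmitate, which is secured by the much faster oxidative addition to the iodide at 25 °C and by shielding of the faces anti to the two C–O bonds (C1 gem-dimethyl and C5 methyl groups in ring A, the C6' chain and the pseudo-axial C1' methyl group in the ε ring). The mildly basic medium, free of Lewis acids, also spares the acid-labile 5,6-epoxide from furanoid rearrangement and is too weak to hydrolyse the secondary palmitates.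

Compound list
1 | ketoisophorone (2,6,6-trimethylcyclohex-2-ene-1,4-dione) | CC1=CC(=O)CC(C)(C)C1=O | starting material
2 | (4R)-4-hydroxy-2,6,6-trimethylcyclohex-2-en-1-one | CC1=C[C@H](O)CC(C)(C)C1=O | intermediate
3 | (4R)-4-(tert-butyldimethylsilyloxy)-2,6,6-trimethylcyclohex-2-en-1-one | CC1=C[C@H](O[Si](C)(C)C(C)(C)C)CC(C)(C)C1=O | intermediate
4 | lithium (4S)-4-(tert-butyldimethylsilyloxy)-2,6,6-trimethylcyclohex-1-en-1-olate | [Li+].CC1=C([O-])C(C)(C)C[C@@H](O[Si](C)(C)C(C)(C)C)C1 | intermediate
5 | (4S)-4-(tert-butyldimethylsilyloxy)-2,6,6-trimethylcyclohex-1-en-1-yl trifluoromethanesulfonate | CC1=C(OS(=O)(=O)C(F)(F)F)C(C)(C)C[C@@H](O[Si](C)(C)C(C)(C)C)C1 | intermediate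
6 | tert-butyldimethyl{[(1S)-3,5,5-trimethyl-4-(trimethylsilylethynyl)cyclohex-3-en-1-yl]oxy}silane | CC1=C(C#C[Si](C)(C)C)C(C)(C)C[C@@H](O[Si](C)(C)C(C)(C)C)C1 | intermediate
7 | (1S)-4-ethynyl-3,5,5-trimethylcyclohex-3-en-1-ol | CC1=C(C#C)C(C)(C)C[C@@H](O)C1 | intermediate
8 | (1R,3R,6R)-6-ethynyl-1,5,5-trimethyl-7-oxabicyclo[4.1.0]heptan-3-ol | O[C@@H]1CC(C)(C)[C@]2(C#C)O[C@]2(C)C1 | intermediate
9 | palmitic acid | CCCCCCCCCCCCCCCC(=O)O | starting material
10 | (1R,3S,6R)-6-ethynyl-1,5,5-trimethyl-7-oxabicyclo[4.1.0]heptan-3-yl hexadecanoate | CCCCCCCCCCCCCCCC(=O)O[C@H]1CC(C)(C)[C@]2(C#C)O[C@]2(C)C1 | intermediate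
11 | tert-butyldimethyl{[(1R)-3,5,5-trimethyl-4-methylidenecyclohex-2-en-1-yl]oxy}silane | CC1=C[C@H](O[Si](C)(C)C(C)(C)C)CC(C)(C)C1=C | intermediate
12 | 9-{[(1R,4R)-4-(tert-butyldimethylsilyloxy)-2,6,6-trimethylcyclohex-2-en-1-yl]methyl}-9-borabicyclo[3.3.1]nonane | C1CC2CCCC(C1)B2C[C@H]3C(C)=C[C@H](O[Si](C)(C)C(C)(C)C)CC3(C)C | intermediate
13 | [(1R,4R)-4-(tert-butyldimethylsilyloxy)-2,6,6-trimethylcyclohex-2-en-1-yl]methanol | OC[C@H]1C(C)=C[C@H](O[Si](C)(C)C(C)(C)C)CC1(C)C | intermediate
14 | (1R,4R)-4-(tert-butyldimethylsilyloxy)-2,6,6-trimethylcyclohex-2-ene-1-carbaldehyde | O=C[C@H]1C(C)=C[C@H](O[Si](C)(C)C(C)(C)C)CC1(C)C | intermediate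
15 | 2-{(E)-2-[(1R,4R)-4-(tert-butyldimethylsilyloxy)-2,6,6-trimethylcyclohex-2-en-1-yl]ethenyl}-4,4,5,5-tetramethyl-1,3,2-dioxaborolane | CC1(C)OB(/C=C/[C@H]2C(C)=C[C@H](O[Si](C)(C)C(C)(C)C)CC2(C)C)OC1(C)C | intermediate
16 | (1R,4R)-3,5,5-trimethyl-4-[(E)-2-(4,4,5,5-tetramethyl-1,3,2-dioxaborolan-2-yl)ethenyl]cyclohex-2-en-1-ol | CC1(C)OB(/C=C/[C@H]2C(C)=C[C@H](O)CC2(C)C)OC1(C)C | intermediate
17 | (1R,4R)-3,5,5-trimethyl-4-[(E)-2-(4,4,5,5-tetramethyl-1,3,2-dioxaborolan-2-yl)ethenyl]cyclohex-2-en-1-yl hexadecanoate | CC1(C)OB(/C=C/[C@H]2C(C)=C[C@H](OC(=O)CCCCCCCCCCCCCCC)CC2(C)C)OC1(C)C | intermediate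
18 | but-2-yn-1-ol | CC#CCO | starting material
19 | diisobutylaluminium but-2-yn-1-oxide | CC#CCO[Al](CC(C)C)CC(C)C | intermediate
20 | chloro{(E)-4-[(diisobutylalumanyl)oxy]but-2-en-2-yl}zirconocene | C/C(=C\CO[Al](CC(C)C)CC(C)C)[Zr](Cl)(C1C=CC=C1)C1C=CC=C1 | intermediate
21 | (E)-3-iodobut-2-en-1-ol | I/C(C)=C/CO | intermediate
22 | diethyl [(E)-3-iodobut-2-en-1-yl]phosphonate | I/C(C)=C/CP(=O)(OCC)OCC | intermediate
23 | (2E,4E,6E)-2,7-dimethylocta-2,4,6-trienedial | O=C/C(C)=C/C=C/C=C(C)/C=O | starting material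
24 | sodium salt of the α-carbanion of 22 | [Na+].I/C(C)=C/[CH-]P(=O)(OCC)OCC | intermediate
25 | (2E,4E,6E,8E,10E)-11-iodo-2,7-dimethyldodeca-2,4,6,8,10-pentaenal | I/C(C)=C/C=C/C(C)=C/C=C/C=C(C)/C=O | intermediate
26 | (2E,4E,6E,8E,10E,12E,14E)-2,15-diiodo-6,11-dimethylhexadeca-2,4,6,8,10,12,14-heptaene | I/C(C)=C/C=C/C(C)=C/C=C/C=C(C)/C=C/C=C(C)/I | intermediate
27 | (1R,4R)-4-[(1E,3E,5E,7E,9E,11E,13E,15E)-16-iodo-3,7,12-trimethylheptadeca-1,3,5,7,9,11,13,15-octaen-1-yl]-3,5,5-trimethylcyclohex-2-en-1-yl hexadecanoate | I/C(C)=C/C=C/C(C)=C/C=C/C=C(C)/C=C/C=C(C)/C=C/[C@H]1C(C)=C[C@H](OC(=O)CCCCCCCCCCCCCCC)CC1(C)C | intermediate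
28 | (1R,3S,6S)-1,5,5-trimethyl-6-[(E)-2-(4,4,5,5-tetramethyl-1,3,2-dioxaborolan-2-yl)ethenyl]-7-oxabicyclo[4.1.0]heptan-3-yl hexadecanoate | CCCCCCCCCCCCCCCC(=O)O[C@H]1CC(C)(C)[C@]2(/C=C/B3OC(C)(C)C(C)(C)O3)O[C@]2(C)C1 | intermediate
29 | (3S,5R,6S,3'R,6'R)-5,6-epoxy-5,6-dihydro-β,ε-carotene-3,3'-diyl dihexadecanoate | CCCCCCCCCCCCCCCC(=O)O[C@H]1CC(C)(C)[C@]2(/C=C/C(C)=C/C=C/C(C)=C/C=C/C=C(C)/C=C/C=C(C)/C=C/[C@H]3C(C)=C[C@H](OC(=O)CCCCCCCCCCCCCCC)CC3(C)C)O[C@]2(C)C1 | target

Total step count: 18. Longest linear sequence: 10 steps (1, 2, 8, 9, 10, 11, 12, 13, 17, 18).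

Steps most likely to fail

Step 18.
- What may go wrong: slow boron-to-palladium transfer at the alkenyl group next to the quaternary C6. This would leave time for protodeboronation, for ionisation of the vinyl epoxide or the allylic ester by zerovalent palladium, and for E/Z scrambling of the iodide.
- Fallback: it sets out from 10 and abandons boron, base and water. Palladium-catalysed syn-hydrostannation (Bu3SnH, PdCl2(PPh3)2, THF, 0 °C) gives the isolated and purified (1R,3S,6S)-1,5,5-trimethyl-6-[(E)-2-(tributylstannyl)ethenyl]-7-oxabicyclo[4.1.0]heptan-3-yl hexadecanoate F1. A neutral Stille coupling of this stannane with 27 (Pd2(dba)3, AsPh3, NMP, 25 °C, dark) forms the same C8–C9 bond and comes back to the route at 29.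

Step 17.
- What may go wrong: over-coupling at both equivalent termini, and decay of the heptaenyl diiodide during the reaction and its recovery.
- Fallback: it sets out from 17 and 21 and avoids any statistical event on the long chain.
  - Suzuki–Miyaura coupling of 17 with 21 gives (1R,4R)-4-[(1E,3E)-5-hydroxy-3-methylpenta-1,3-dien-1-yl]-3,5,5-trimethylcyclohex-2-en-1-yl hexadecanoate F2.
  - P(OEt)3 and ZnI2 convert it into (1R,4R)-4-[(1E,3E)-5-(diethoxyphosphoryl)-3-methylpenta-1,3-dien-1-yl]-3,5,5-trimethylcyclohex-2-en-1-yl hexadecanoate F3.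
  - In parallel, anion 24 is added to an excess of 23, so that the less electrophilic iodopentaenal 25 can be isolated.
  - Horner–Wadsworth–Emmons olefination of 25 with the anion of the phosphonate (NaN(SiMe3)2, THF, −78 °C) forms C11'=C12' and comes back to the route at 27.

Step 9.
- What may go wrong: poor facial selectivity of hydrogen delivery to C6', or sluggish hydroboration of the conjugated, neopentyl-flanked methylidene group.
- Fallback: it sets out from 3 and replaces steps 8–10.
  - Corey–Chaykovsky epoxidation with dimethylsulfonium methylide (Me3SI, NaH, DMSO/THF, 0 °C) gives tert-butyldimethyl{[(3R,6R)-4,8,8-trimethyl-1-oxaspiro[2.5]oct-4-en-6-yl]oxy}silane F4.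
  - Meinwald rearrangement (MgBr2·OEt2, Et2O, −20 °C) opens the allylic C–O bond and shifts hydride from the CH2 group to C6'.
  - The C6' epimers are diastereomers because C3' is fixed, so they are separated on silica. The route is rejoined at 14.

Further compounds
F1 | step 18 | (1R,3S,6S)-1,5,5-trimethyl-6-[(E)-2-(tributylstannyl)ethenyl]-7-oxabicyclo[4.1.0]heptan-3-yl hexadecanoate | CCCCCCCCCCCCCCCC(=O)O[C@H]1CC(C)(C)[C@]2(/C=C/[Sn](CCCC)(CCCC)CCCC)O[C@]2(C)C1
F2 | step 17 | (1R,4R)-4-[(1E,3E)-5-hydroxy-3-methylpenta-1,3-dien-1-yl]-3,5,5-trimethylcyclohex-2-en-1-yl hexadecanoate | OC/C=C(C)/C=C/[C@H]1C(C)=C[C@H](OC(=O)CCCCCCCCCCCCCCC)CC1(C)C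
F3 | step 17 | (1R,4R)-4-[(1E,3E)-5-(diethoxyphosphoryl)-3-methylpenta-1,3-dien-1-yl]-3,5,5-trimethylcyclohex-2-en-1-yl hexadecanoate | CCOP(=O)(OCC)C/C=C(C)/C=C/[C@H]1C(C)=C[C@H](OC(=O)CCCCCCCCCCCCCCC)CC1(C)C
F4 | step 9 | tert-butyldimethyl{[(3R,6R)-4,8,8-trimethyl-1-oxaspiro[2.5]oct-4-en-6-yl]oxy}silane | CC1=C[C@H](O[Si](C)(C)C(C)(C)C)CC(C)(C)[C@]12CO2
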